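The blue run, charged more heavily than the grey run, reads the higher target, 59.2% against 48.9% at 0.500 h. The flask is charged less than either; its target is reckoned below one process at a time.

| flask | starting material | remark | time |
|---|---|---|---|
| grey | 0.070 M | run made earlier |  |
| blue | 0.11 M | run made earlier |  |
| flask | 0.050 M |  | 15 h |

- grey (time / h: target / %, starting material / %): 0.100: 39.0, 59.1; 0.200: 46.3, 45.7; 0.500: 48.9, 32.5; 1.00: 39.6, 28.0; 2.00: 28.0, 20.6; 4.00: 15.5, 18.4; 10.0: 5.3, 13.4
- blue (time / h: target / %, starting material / %): 0.100: 46.9, 50.3; 0.200: 56.2, 33.6; 0.500: 59.2, 21.1; 1.00: 51.0, 18.6; 2.00: 33.3, 19.3; 4.00: 13.2, 13.5; 10.0: 4.7, 6.7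

(standard deviation of a reading: 1 percentage point)

- percentages count the starting material that a species holds: one target counts as two
- a reading or a percentage of target counts all its forms, free or not

- the best time, 15 h at the latest, for target
- the amount of target, in percent of the starting material charged, at that time
- the first time at which target reaches 24%, in the same percent

1. Main step alone: two starting material give one target. The grey reading at 0.100 h gives a second-order constant, counted on starting material lost, of 98.9 M⁻¹ h⁻¹. The flask's first half-life by this step alone is then 0.202 h, and this reckoning puts the level asked at 0.0639 h.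

2. Reverse step added: in the grey run at 1.00 h, c(target) over c(starting material) squared reads 36.1 M⁻¹. The blue run reads 67.0 M⁻¹, but the grey charge lies nearer the flask. This gives the balance ceiling, the equilibrium yield of target at a given charge with no other step running: 59.4% in the flask, 64.3% in the grey run.

3. Loss added: at 1.00 h the grey run's two species leave 32 percentage points unaccounted for, so a further product forms. The grey peak reading is 76.0% of its ceiling. If the flask keeps the same share, its best is reckoned at 45.2%, taken near 0.500 h, where both runs read their highest target.

The forecast puts the best at 42% at 0.45 h and the level asked at 0.075 h, holding that “the target has nearly gone, so the maximum is this early peak”; its best lies below the reckoning above.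

The flask gives 47.6% at 0.423 h, and first reaches the level at 0.0644 h. That best stands 2.4 points above the reckoning. At that time side product holds 12.0%. The flask thus keeps 80.1% of its ceiling.

    2 starting material ⇌ target (K = 37.0 M⁻¹, k = 0.0150 M⁻¹ s⁻¹)
    starting material + target → side product (k = 0.00540 M⁻¹ s⁻¹)
    crystals ⇌ target, rate k3*(cs3 - [target]) while solid is left; crystals form when [target] > cs3 (solubility = 18.0 mM, k = 0.00550 s⁻¹)
    starting material → decomposition product (k = 6.80 × 10⁻⁸ s⁻¹)

A neighbour charged with 0.013 M has a reckoned ceiling of 37.1%, and the share kept in the flask gives 29.7% there. Its computed best is 32.3%.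

(All runs come from a simulation from invented constants.)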